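**Plan**

- Retrosynthesis: the two aryl pivalates go last. The C1'–C8a' bond of the tetralin is then cut, which turns the carbocycle back into a second 2-aryl-4-benzyltetrahydrofuran. Next come the C5–C5' biaryl bond (Suzuki), and in each half the ArCH2–C4 bond (aryl Grignard on a spiro-epoxide) and the C3–C4 ring bond (radical cyclisation).
- Forward: 5-bromovanillin is taken to one common bromoaryl spiro-epoxide 10, whose tetrahydrofuran ring is closed by a trivalent-titanium radical cyclisation. Epoxide 10 is opened once with an isovanillyl and once with a vanillyl Grignard reagent, the halves are joined by Suzuki coupling, and the tetralin ring is closed last by acid.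
- Stereochemistry: C2 comes from a Sharpless kinetic resolution, C3 from the trans-selective radical cyclisation, C4 from epoxidation anti to the C3 side chain, and C1' from the chair-like Friedel–Crafts closure.
- Enabling feature: C1' is a benzylic carbon para to the ring D phenol and is bonded to C8a' of ring B, which lies para to the ring B methoxy group. The carbocycle C1'–C2'–C3'–C4'–C4a'–C8a' is therefore the Friedel–Crafts isomer of a tetrahydrofuran O–C1'–C2'–C3'–CH2 whose pendant vanillyl ring becomes ring B.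

Key step: step 17

Remark on locants and supply: in each tetrahydrofuran O1, C2 (aryl), C3 (CH2OH), C4 (tertiary carbinol with the benzyl group), C5; in the tetralin C1' (aryl), C2' (CH2OH), C3' (carbinol), C4', C4a', C8a'; rings C and D are the biaryl-linked guaiacyl rings on the tetrahydrofuran and on the tetralin, ring B is the aromatic ring of the tetralin; compounds 1, 3, 6, 11 and 18 are taken as commercial.

**Route**

Step 1
Reactants: 1 5-bromovanillin
Product: 2 3-bromo-5-methoxy-4-(triisopropylsilyloxy)benzaldehyde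
Conditions: iPr3SiCl, imidazole, DMF, rt
Reagents that add atoms: chlorotriisopropylsilane, CC(C)[Si](Cl)(C(C)C)C(C)C
Why: Silyl ether formation masks the acidic phenol with a bulky group that tolerates Grignard, epoxidation and radical conditions and is later cleaved by fluoride faster than an alkyl silyl ether.

Step 2
Reactants: 2 3-bromo-5-methoxy-4-(triisopropylsilyloxy)benzaldehyde; 3 vinylmagnesium bromide
Product: 4 rac-1-[3-bromo-5-methoxy-4-(triisopropylsilyloxy)phenyl]prop-2-en-1-ol
Conditions: THF, −78 → 0 °C; aq. NH4Cl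
Reagents that add atoms: none
Why: Grignard 1,2-addition to the aldehyde gives the racemic aryl vinyl carbinol that the resolution needs.

Step 3
Reactants: 4 rac-1-[3-bromo-5-methoxy-4-(triisopropylsilyloxy)phenyl]prop-2-en-1-ol
Product: 5 (R)-[3-bromo-5-methoxy-4-(triisopropylsilyloxy)phenyl][(S)-oxiran-2-yl]methanol (anti epoxy alcohol)
Conditions: Ti(OiPr)4 (0.15 equiv), D-(−)-diisopropyl tartrate (0.2 equiv), tBuOOH (0.45 equiv), 4 Å molecular sieves, CH2Cl2, −20 °C
Reagents that add atoms: tert-butyl hydroperoxide, CC(C)(C)OO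
Why: In this Sharpless kinetic resolution the D-(−)-tartrate catalyst should epoxidise the S alcohol much faster than the R alcohol, which fixes the carbinol centre that becomes C2 (the unreacted R alcohol is removed by chromatography, and the epoxide centre is erased in step 5).

Step 4
Reactants: 5 (R)-[3-bromo-5-methoxy-4-(triisopropylsilyloxy)phenyl][(S)-oxiran-2-yl]methanol; 6 propargyl bromide
Product: 7 (S)-2-{(R)-[3-bromo-5-methoxy-4-(triisopropylsilyloxy)phenyl](prop-2-yn-1-yloxy)methyl}oxirane
Conditions: NaH, Bu4NI (cat.), THF, 0 °C → rt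
Reagents that add atoms: none
Why: Williamson etherification of the sodium alkoxide with the reactive propargylic bromide leaves the carbinol centre untouched and, in aprotic THF, should outrun Payne rearrangement.

Step 5
Reactants: 7 (S)-2-{(R)-[3-bromo-5-methoxy-4-(triisopropylsilyloxy)phenyl](prop-2-yn-1-yloxy)methyl}oxirane
Product: 8 {(2S,3R)-2-[3-bromo-5-methoxy-4-(triisopropylsilyloxy)phenyl]-4-methylenetetrahydrofuran-3-yl}methanol
Conditions: Cp2TiCl2 (2.5 equiv), Zn dust, THF, rt, slow addition of 7; then 1 M HCl, 0 °C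
Reagents that add atoms: none
Why: In this Nugent–RajanBabu reaction trivalent titanium (Cp2TiCl) opens the epoxide to the secondary β-titanoxy radical, which closes 5-exo-dig onto the alkyne; with the C2 aryl group pseudo-equatorial in the chair-like transition state, C3 should be set trans to it whatever the epoxide configuration was.

Step 6
Reactants: 8 {(2S,3R)-2-[3-bromo-5-methoxy-4-(triisopropylsilyloxy)phenyl]-4-methylenetetrahydrofuran-3-yl}methanol
Product: 9 tert-butyl({(2S,3R)-2-[3-bromo-5-methoxy-4-(triisopropylsilyloxy)phenyl]-4-methylenetetrahydrofuran-3-yl}methoxy)dimethylsilane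
Conditions: tBuMe2SiCl, imidazole, DMF, 0 °C → rt
Reagents that add atoms: tert-butyldimethylsilyl chloride, CC(C)(C)[Si](C)(C)Cl
Why: Silylation of the primary alcohol removes a hydroxyl that could direct the peracid and turns the C3 side chain into a bulky shield for the next step.

Step 7
Reactants: 9 tert-butyl({(2S,3R)-2-[3-bromo-5-methoxy-4-(triisopropylsilyloxy)phenyl]-4-methylenetetrahydrofuran-3-yl}methoxy)dimethylsilane
Product: 10 (3R,6S,7R)-6-[3-bromo-5-methoxy-4-(triisopropylsilyloxy)phenyl]-7-[(tert-butyldimethylsilyloxy)methyl]-1,5-dioxaspiro[2.4]heptane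
Conditions: mCPBA, NaHCO3, CH2Cl2, 0 °C
Reagents that add atoms: meta-chloroperoxybenzoic acid, OOC(=O)c1cccc(Cl)c1
Why: Prilezhaev epoxidation of the exocyclic 1,1-disubstituted alkene should occur on the ring face opposite to the adjacent silyloxymethyl group, which places the epoxide oxygen trans to the C3 side chain and so sets C4.

Step 8
Reactants: 11 5-bromo-2-methoxyphenol
Product: 12 (5-bromo-2-methoxyphenoxy)triisopropylsilane
Conditions: iPr3SiCl, imidazole, DMF, rt
Reagents that add atoms: chlorotriisopropylsilane, CC(C)[Si](Cl)(C(C)C)C(C)C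
Why: Silyl ether formation protects the phenol so that the aryl bromide can be turned into a Grignard reagent.

Step 9
Reactants: 10 (3R,6S,7R)-6-[3-bromo-5-methoxy-4-(triisopropylsilyloxy)phenyl]-7-[(tert-butyldimethylsilyloxy)methyl]-1,5-dioxaspiro[2.4]heptane; 12 (5-bromo-2-methoxyphenoxy)triisopropylsilane
Product: 14 (3S,4R,5S)-5-[3-bromo-5-methoxy-4-(triisopropylsilyloxy)phenyl]-4-[(tert-butyldimethylsilyloxy)methyl]-3-[4-methoxy-3-(triisopropylsilyloxy)benzyl]tetrahydrofuran-3-ol, via isovanillyl Grignard reagent 13 (not isolated)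
Conditions: 12, Mg, THF, 50 °C; then CuI (0.2 equiv), 10, THF, −30 → 0 °C; aq. NH4Cl
Reagents that add atoms: none
Why: Copper-catalysed epoxide opening by the aryl Grignard reagent is an SN2 attack at the unhindered CH2 terminus, so the tertiary C4–O bond keeps its configuration while the isovanillyl CH2–aryl bond forms.

Step 10
Reactants: 14 (3S,4R,5S)-5-[3-bromo-5-methoxy-4-(triisopropylsilyloxy)phenyl]-4-[(tert-butyldimethylsilyloxy)methyl]-3-[4-methoxy-3-(triisopropylsilyloxy)benzyl]tetrahydrofuran-3-ol
Product: 15 (3S,4R,5S)-5-(3-bromo-4-hydroxy-5-methoxyphenyl)-4-[(tert-butyldimethylsilyloxy)methyl]-3-(3-hydroxy-4-methoxybenzyl)tetrahydrofuran-3-ol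
Conditions: Bu4NF (2.1 equiv), THF, −20 °C, short reaction time; aq. NH4Cl
Reagents that add atoms: none
Why: Fluoride desilylation is much faster for aryl silyl ethers (phenoxide leaving groups) than for the primary alkyl silyl ether, so only the ring C and isovanillyl phenols should be set free.

Step 11
Reactants: 15 (3S,4R,5S)-5-(3-bromo-4-hydroxy-5-methoxyphenyl)-4-[(tert-butyldimethylsilyloxy)methyl]-3-(3-hydroxy-4-methoxybenzyl)tetrahydrofuran-3-ol
Product: 16 bis-pivalate of 15 (ring C phenol and isovanillyl phenol esterified)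
Conditions: tBuCOCl, Et3N, DMAP (cat.), CH2Cl2, 0 °C → rt
Reagents that add atoms: pivaloyl chloride, CC(C)(C)C(=O)Cl
Why: DMAP-catalysed acylation esterifies the two phenols while the hindered tertiary alcohol stays free, and it installs the electron-withdrawing esters that later switch off ring C.

Step 12
Reactants: 16 bis-pivalate of 15
Product: 17 pinacol boronate of 16 (Bpin in place of Br on ring C)
Conditions: B2pin2, Pd(dppf)Cl2 (5 mol%; dppf = 1,1'-bis(diphenylphosphino)ferrocene), KOAc, 1,4-dioxane, 85 °C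
Reagents that add atoms: bis(pinacolato)diboron, CC1(C)OB(OC1(C)C)B1OC(C)(C)C(C)(C)O1
Why: Miyaura borylation under weakly basic acetate conditions should convert the aryl bromide into the boronate without harm to the aryl pivalates, the silyl ether or the tertiary alcohol.

Step 13
Reactants: 18 4-bromo-2-methoxyphenol
Product: 19 (4-bromo-2-methoxyphenoxy)triisopropylsilane
Conditions: iPr3SiCl, imidazole, DMF, rt
Reagents that add atoms: chlorotriisopropylsilane, CC(C)[Si](Cl)(C(C)C)C(C)C
Why: Silyl ether formation protects the phenol so that the aryl bromide can be turned into a Grignard reagent.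

Step 14
Reactants: 10 (3R,6S,7R)-6-[3-bromo-5-methoxy-4-(triisopropylsilyloxy)phenyl]-7-[(tert-butyldimethylsilyloxy)methyl]-1,5-dioxaspiro[2.4]heptane; 19 (4-bromo-2-methoxyphenoxy)triisopropylsilane
Product: 21 (3S,4R,5S)-5-[3-bromo-5-methoxy-4-(triisopropylsilyloxy)phenyl]-4-[(tert-butyldimethylsilyloxy)methyl]-3-[3-methoxy-4-(triisopropylsilyloxy)benzyl]tetrahydrofuran-3-ol, via vanillyl Grignard reagent 20 (not isolated)
Conditions: 19, Mg, THF, 50 °C; then CuI (0.2 equiv), 10, THF, −30 → 0 °C; aq. NH4Cl
Reagents that add atoms: none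
Why: The same copper-catalysed SN2 epoxide opening at the CH2 terminus attaches the vanillyl ring, the future ring B, with C4 unchanged.

Step 15
Reactants: 17 pinacol boronate of 16; 21 (3S,4R,5S)-5-[3-bromo-5-methoxy-4-(triisopropylsilyloxy)phenyl]-4-[(tert-butyldimethylsilyloxy)methyl]-3-[3-methoxy-4-(triisopropylsilyloxy)benzyl]tetrahydrofuran-3-ol
Product: 22 C5–C5' biaryl of the ring C half (aryl pivalates, alkyl silyl ether) and the ring D half (aryl and alkyl silyl ethers)
Conditions: Pd(OAc)2 (5 mol%), SPhos (2-dicyclohexylphosphino-2',6'-dimethoxybiphenyl, 10 mol%), K3PO4, toluene/H2O (10:1), 70 °C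
Reagents that add atoms: none
Why: Suzuki–Miyaura coupling with a dialkylbiarylphosphine ligand is suited to partners that each carry one ortho oxygen substituent, the mild phosphate base should spare the hindered pivalates, and traces of the minor enantiomer of either half end up in separable diastereomers.

Step 16
Reactants: 22 C5–C5' biaryl of the ring C half and the ring D half
Product: 23 unsymmetrical bis-tetrahydrofuran dimer with ring C and isovanillyl phenols as pivalates and all other hydroxyl groups free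
Conditions: Bu4NF/AcOH (1:1, excess), THF, 0 °C → rt
Reagents that add atoms: none
Why: Acetic-acid-buffered fluoride desilylation removes the two aryl and two alkyl silyl ethers, and the buffer keeps the freed ring D phenol protonated so that the neighbouring ring C pivalate should neither migrate nor be cleaved.

Step 17
Reactants: 23 unsymmetrical bis-tetrahydrofuran dimer
Product: 24 bis-pivalate of the target (ring D half now the (1'S,2'S,3'S)-aryltetralin, ring C half unchanged)
Conditions: CF3CO2H (10 equiv), CH2Cl2, 0 °C; aq. NaHCO3/MeOH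
Reagents that add atoms: none
Why: Acid protonates the ether oxygen of the tetrahydrofuran on ring D and heterolysis of its bond to C1' leaves a benzylic cation stabilised by the para-hydroxyl group (the O-protonated form of a para-quinone methide); C6 of the pendant vanillyl ring, the position para to its methoxy group, attacks C1' and proton loss rearomatises ring B. The closest known reaction is the acid-mediated isomerisation of 2-aryl-4-benzyltetrahydrofuran lignans to aryltetralins (olivil to cycloolivil). The six-membered carbocycle C1'–C2'–C3'–C4'–C4a'–C8a' closes by intramolecular Friedel–Crafts alkylation, 6-exo-trig with respect to the C1'=C(aryl) bond of the quinone methide, while the five-membered ether ring opens. The new stereocentre C1' is controlled by C2': in the chair-like transition state the ring D aryl group and the C2' hydroxymethyl group are both pseudo-equatorial, so the aryl group should end trans to the C2' branch. The step needs ionisation at the ring D side only, which the free para-hydroxyl there and the para-pivaloyloxy group on ring C should secure, with the isovanillyl pivalate weakening that ring as a nucleophile in addition. Return of the primary hydroxyl merely re-forms the ether reversibly, whereas the C–C closure cannot revert, so the material should collect in the tetralin.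

Step 18
Reactants: 24 bis-pivalate of the target
Product: 25 CNP0252244.1
Conditions: NaOMe (6 equiv), degassed MeOH, 0 °C → rt; aq. NH4Cl
Reagents that add atoms: none
Why: Methanolysis (transesterification) of the two aryl pivalates is far faster than any reaction of the alcohols or ethers and should release the last two phenols without touching a stereocentre.

**Compound list**

1 | 5-bromovanillin | COc1cc(C=O)cc(Br)c1O | starting material
2 | 3-bromo-5-methoxy-4-(triisopropylsilyloxy)benzaldehyde | COc1cc(C=O)cc(Br)c1O[Si](C(C)C)(C(C)C)C(C)C | intermediate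
3 | vinylmagnesium bromide | C=C[Mg]Br | starting material
4 | rac-1-[3-bromo-5-methoxy-4-(triisopropylsilyloxy)phenyl]prop-2-en-1-ol | COc1cc(C(O)C=C)cc(Br)c1O[Si](C(C)C)(C(C)C)C(C)C | intermediate
5 | (R)-[3-bromo-5-methoxy-4-(triisopropylsilyloxy)phenyl][(S)-oxiran-2-yl]methanol | O[C@H](c1cc(OC)c(O[Si](C(C)C)(C(C)C)C(C)C)c(Br)c1)[C@@H]1CO1 | intermediate
6 | propargyl bromide | C#CCBr | starting material
7 | (S)-2-{(R)-[3-bromo-5-methoxy-4-(triisopropylsilyloxy)phenyl](prop-2-yn-1-yloxy)methyl}oxirane | C#CCO[C@H](c1cc(OC)c(O[Si](C(C)C)(C(C)C)C(C)C)c(Br)c1)[C@@H]1CO1 | intermediate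
8 | {(2S,3R)-2-[3-bromo-5-methoxy-4-(triisopropylsilyloxy)phenyl]-4-methylenetetrahydrofuran-3-yl}methanol | C=C1CO[C@H](c2cc(OC)c(O[Si](C(C)C)(C(C)C)C(C)C)c(Br)c2)[C@H]1CO | intermediate
9 | tert-butyldimethylsilyl ether of 8 | C=C1CO[C@H](c2cc(OC)c(O[Si](C(C)C)(C(C)C)C(C)C)c(Br)c2)[C@H]1CO[Si](C)(C)C(C)(C)C | intermediate
10 | (3R,6S,7R)-6-[3-bromo-5-methoxy-4-(triisopropylsilyloxy)phenyl]-7-[(tert-butyldimethylsilyloxy)methyl]-1,5-dioxaspiro[2.4]heptane | C1O[C@@]12CO[C@H](c3cc(OC)c(O[Si](C(C)C)(C(C)C)C(C)C)c(Br)c3)[C@H]2CO[Si](C)(C)C(C)(C)C | intermediate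
11 | 5-bromo-2-methoxyphenol | COc1ccc(Br)cc1O | starting material
12 | (5-bromo-2-methoxyphenoxy)triisopropylsilane | COc1ccc(Br)cc1O[Si](C(C)C)(C(C)C)C(C)C | intermediate
13 | [4-methoxy-3-(triisopropylsilyloxy)phenyl]magnesium bromide | COc1ccc([Mg]Br)cc1O[Si](C(C)C)(C(C)C)C(C)C | intermediate (not isolated)
14 | (3S,4R,5S)-5-[3-bromo-5-methoxy-4-(triisopropylsilyloxy)phenyl]-4-[(tert-butyldimethylsilyloxy)methyl]-3-[4-methoxy-3-(triisopropylsilyloxy)benzyl]tetrahydrofuran-3-ol | COc1ccc(C[C@@]2(O)CO[C@H](c3cc(OC)c(O[Si](C(C)C)(C(C)C)C(C)C)c(Br)c3)[C@H]2CO[Si](C)(C)C(C)(C)C)cc1O[Si](C(C)C)(C(C)C)C(C)C | intermediate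
15 | (3S,4R,5S)-5-(3-bromo-4-hydroxy-5-methoxyphenyl)-4-[(tert-butyldimethylsilyloxy)methyl]-3-(3-hydroxy-4-methoxybenzyl)tetrahydrofuran-3-ol | COc1ccc(C[C@@]2(O)CO[C@H](c3cc(OC)c(O)c(Br)c3)[C@H]2CO[Si](C)(C)C(C)(C)C)cc1O | intermediate
16 | bis-pivalate of 15 (ring C and isovanillyl phenols) | COc1ccc(C[C@@]2(O)CO[C@H](c3cc(OC)c(OC(=O)C(C)(C)C)c(Br)c3)[C@H]2CO[Si](C)(C)C(C)(C)C)cc1OC(=O)C(C)(C)C | intermediate
17 | pinacol boronate of 16 (Bpin in place of Br) | COc1ccc(C[C@@]2(O)CO[C@H](c3cc(OC)c(OC(=O)C(C)(C)C)c(c3)B3OC(C)(C)C(C)(C)O3)[C@H]2CO[Si](C)(C)C(C)(C)C)cc1OC(=O)C(C)(C)C | intermediate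
18 | 4-bromo-2-methoxyphenol | COc1cc(Br)ccc1O | starting material
19 | (4-bromo-2-methoxyphenoxy)triisopropylsilane | COc1cc(Br)ccc1O[Si](C(C)C)(C(C)C)C(C)C | intermediate
20 | [3-methoxy-4-(triisopropylsilyloxy)phenyl]magnesium bromide | COc1cc([Mg]Br)ccc1O[Si](C(C)C)(C(C)C)C(C)C | intermediate (not isolated)
21 | (3S,4R,5S)-5-[3-bromo-5-methoxy-4-(triisopropylsilyloxy)phenyl]-4-[(tert-butyldimethylsilyloxy)methyl]-3-[3-methoxy-4-(triisopropylsilyloxy)benzyl]tetrahydrofuran-3-ol | COc1cc(C[C@@]2(O)CO[C@H](c3cc(OC)c(O[Si](C(C)C)(C(C)C)C(C)C)c(Br)c3)[C@H]2CO[Si](C)(C)C(C)(C)C)ccc1O[Si](C(C)C)(C(C)C)C(C)C | intermediate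
22 | C5–C5' biaryl of the ring C half (16 without Br) and the ring D half (21 without Br), (3S,4R,5S) in both tetrahydrofuranol units | COc1ccc(C[C@@]2(O)CO[C@H](c3cc(OC)c(OC(=O)C(C)(C)C)c(c3)-c3cc(cc(OC)c3O[Si](C(C)C)(C(C)C)C(C)C)[C@H]3OC[C@](O)(Cc4ccc(O[Si](C(C)C)(C(C)C)C(C)C)c(OC)c4)[C@@H]3CO[Si](C)(C)C(C)(C)C)[C@H]2CO[Si](C)(C)C(C)(C)C)cc1OC(=O)C(C)(C)C | intermediate
23 | unsymmetrical bis-tetrahydrofuran dimer: ring C and isovanillyl phenols as pivalates, ring D phenol, vanillyl phenol and all alcohols free | COc1ccc(C[C@@]2(O)CO[C@H](c3cc(OC)c(OC(=O)C(C)(C)C)c(c3)-c3cc(cc(OC)c3O)[C@H]3OC[C@](O)(Cc4ccc(O)c(OC)c4)[C@@H]3CO)[C@H]2CO)cc1OC(=O)C(C)(C)C | intermediate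
24 | bis-pivalate of the target: (1'S,2'S,3'S)-aryltetralin on ring D, (3S,4R,5S)-tetrahydrofuranol on ring C | COc1ccc(C[C@@]2(O)CO[C@H](c3cc(OC)c(OC(=O)C(C)(C)C)c(c3)-c3cc(cc(OC)c3O)[C@H]3c4cc(O)c(OC)cc4C[C@@](O)(CO)[C@@H]3CO)[C@H]2CO)cc1OC(=O)C(C)(C)C | intermediate
25 | CNP0252244.1 | COc1ccc(C[C@@]2(O)CO[C@H](c3cc(OC)c(O)c(-c4cc([C@H]5c6cc(O)c(OC)cc6C[C@@](O)(CO)[C@@H]5CO)cc(OC)c4O)c3)[C@H]2CO)cc1O | target

**Step count and risks**

Total step count: 18. Longest linear sequence: 15 (steps 1–7, 9–12, 15–18).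

Steps most likely to fail:

1. Step 17. The risk is loss of site selectivity: the tetrahydrofuran on ring C may ionise as well, or the acyl group may migrate between the two neighbouring biaryl oxygens before ionisation. The fallback moves the same C1'–C8a' closure in front of the biaryl coupling, where only one tetrahydrofuran is present. It sets out from 21. Buffered Bu4NF/AcOH in THF removes all three silyl groups to give (3S,4R,5S)-5-(3-bromo-4-hydroxy-5-methoxyphenyl)-3-(4-hydroxy-3-methoxybenzyl)-4-(hydroxymethyl)tetrahydrofuran-3-ol F1. CF3CO2H in CH2Cl2 at 0 °C then effects the known acid isomerisation to the bromo aryltetralin (1S,2S,3S)-1-(3-bromo-4-hydroxy-5-methoxyphenyl)-2,3-bis(hydroxymethyl)-6-methoxy-1,2,3,4-tetrahydronaphthalene-3,7-diol F2. Suzuki coupling of F2 with boronate 17 under the conditions of step 15 gives the mono-silyl ether of 24 F3, and HF·pyridine in THF removes the remaining alkyl silyl ether, so the fallback comes back to the route at 24.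

2. Step 7. The risk is poor facial selectivity of the epoxidation, because the C2 aryl group sits on the face that must be attacked. The fallback delivers the oxygen with a bulkier reagent and closes the epoxide afterwards. It sets out from 9. Catalytic OsO4 with N-methylmorpholine N-oxide in acetone/water should dihydroxylate the exocyclic alkene anti to the silyloxymethyl group and give the diol (3R,4R,5S)-5-[3-bromo-5-methoxy-4-(triisopropylsilyloxy)phenyl]-4-[(tert-butyldimethylsilyloxy)methyl]-3-(hydroxymethyl)tetrahydrofuran-3-ol F4, from which any minor diastereomer should be separable. Tosylation of the primary hydroxyl (TsCl, Et3N, CH2Cl2, 0 °C) gives the primary tosylate of F4 F5. NaH in THF then closes the epoxide through the tertiary alkoxide with retention at C4, and the fallback comes back to the route at 10.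

3. Step 15. The risk is slow transmetalation at the hindered ortho-oxygenated centres, protodeboronation, or hydrolysis of the aryl esters by the base. The fallback reverses the polarity of the coupling and installs the esters afterwards. It sets out from 21 and 15. Miyaura borylation of 21 under the conditions of step 12 gives the pinacol boronate of 21 F6. This is coupled with the free bis-phenol bromide 15 (Pd(OAc)2, SPhos, K3PO4, 1,4-dioxane/H2O, 70 °C) to give the biaryl with free ring C and isovanillyl phenols F7. Pivaloylation as in step 11 can only reach these two phenols, because the ring D and vanillyl phenols are still silylated, and the fallback comes back to the route at 22.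

**Further compounds**

F1 | step 17 | (3S,4R,5S)-5-(3-bromo-4-hydroxy-5-methoxyphenyl)-3-(4-hydroxy-3-methoxybenzyl)-4-(hydroxymethyl)tetrahydrofuran-3-ol | COc1cc(C[C@@]2(O)CO[C@H](c3cc(OC)c(O)c(Br)c3)[C@H]2CO)ccc1O
F2 | step 17 | (1S,2S,3S)-1-(3-bromo-4-hydroxy-5-methoxyphenyl)-2,3-bis(hydroxymethyl)-6-methoxy-1,2,3,4-tetrahydronaphthalene-3,7-diol | COc1cc(cc(Br)c1O)[C@H]1c2cc(O)c(OC)cc2C[C@@](O)(CO)[C@@H]1CO
F3 | step 17 | mono-silyl ether of 24 (tert-butyldimethylsilyl on the ring C side primary oxygen) | COc1ccc(C[C@@]2(O)CO[C@H](c3cc(OC)c(OC(=O)C(C)(C)C)c(c3)-c3cc(cc(OC)c3O)[C@H]3c4cc(O)c(OC)cc4C[C@@](O)(CO)[C@@H]3CO)[C@H]2CO[Si](C)(C)C(C)(C)C)cc1OC(=O)C(C)(C)C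
F4 | step 7 | (3R,4R,5S)-5-[3-bromo-5-methoxy-4-(triisopropylsilyloxy)phenyl]-4-[(tert-butyldimethylsilyloxy)methyl]-3-(hydroxymethyl)tetrahydrofuran-3-ol | OC[C@@]1(O)CO[C@H](c2cc(OC)c(O[Si](C(C)C)(C(C)C)C(C)C)c(Br)c2)[C@H]1CO[Si](C)(C)C(C)(C)C
F5 | step 7 | primary tosylate of F4 | Cc1ccc(cc1)S(=O)(=O)OC[C@@]1(O)CO[C@H](c2cc(OC)c(O[Si](C(C)C)(C(C)C)C(C)C)c(Br)c2)[C@H]1CO[Si](C)(C)C(C)(C)C
F6 | step 15 | pinacol boronate of 21 (Bpin in place of Br on ring D) | COc1cc(C[C@@]2(O)CO[C@H](c3cc(OC)c(O[Si](C(C)C)(C(C)C)C(C)C)c(c3)B3OC(C)(C)C(C)(C)O3)[C@H]2CO[Si](C)(C)C(C)(C)C)ccc1O[Si](C(C)C)(C(C)C)C(C)C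
F7 | step 15 | biaryl 22 with free ring C and isovanillyl phenols in place of the pivalates | COc1ccc(C[C@@]2(O)CO[C@H](c3cc(OC)c(O)c(c3)-c3cc(cc(OC)c3O[Si](C(C)C)(C(C)C)C(C)C)[C@H]3OC[C@](O)(Cc4ccc(O[Si](C(C)C)(C(C)C)C(C)C)c(OC)c4)[C@@H]3CO[Si](C)(C)C(C)(C)C)[C@H]2CO[Si](C)(C)C(C)(C)C)cc1O
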